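**Retrosynthetic overview**
1. Phlorofucofuroeckol A ⇐ its octamethyl ether 19; global demethylation is the last step.
2. The dioxin ring (formed last) ⇐ intramolecular Ullmann C–O closure of a hydroquinone onto the ring-C bromide. The diaryl ether before it comes from two successive vinylic substitutions on 2,3-dibromo-5-methoxybenzoquinone 15 (dearomatised vanillin), which becomes the pentaoxygenated ring.
3. The dibenzofuran (formed first, key step 4) ⇐ oxidative dearomatisation of 2-bromo-4,6-dimethoxyphenol 8 to a quinone monoketal, then rearomatising [3+2] annulation with phenol 5 (one C–C and one C–O bond).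
4. Phenol 5 ⇐ Ullmann etherification of bromo-aldehyde 1 with 3,5-dimethoxyphenol 2, then Dakin oxidation; 2 supplies both terminal phloroglucinol rings.
5. Ring order: furan → diaryl ether → dioxin.

Assumption: the target has no stereocentre (its SMILES carries none), so there is no enantiomer to control; 1 and 6 are taken as catalogue compounds.

**Route**

Step 1
Reactants: 1 2-bromo-3,5-dimethoxybenzaldehyde; 2 3,5-dimethoxyphenol
Product: 3 2-(3,5-dimethoxyphenoxy)-3,5-dimethoxybenzaldehyde
Conditions: CuI (10 mol %), N,N-dimethylglycine·HCl (30 mol %), Cs2CO3, dioxane, 100 °C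
Reagents that add atoms: none
Why: Ullmann-type Cu-catalysed diaryl ether synthesis; the C–Br bond is ortho to the formyl group, which activates this hindered bromide towards the unhindered phenoxide, and no stereocentre is formed.

Step 2
Reactants: 3 2-(3,5-dimethoxyphenoxy)-3,5-dimethoxybenzaldehyde
Product: 5 2-(3,5-dimethoxyphenoxy)-3,5-dimethoxyphenol, via aryl formate 4 (not isolated)
Conditions: mCPBA (1.1 equiv), CH2Cl2, 0 °C → rt; NaHCO3 wash; then K2CO3 (cat.), MeOH, rt
Reagents that add atoms: mCPBA O=C(OO)c1cccc(Cl)c1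
Why: Baeyer–Villiger (Dakin-type) oxidation; the ring bearing the ortho aryloxy donor migrates to oxygen and the formate is methanolysed, with cold, near-stoichiometric peracid to spare the electron-rich rings.

Step 3
Reactants: 6 2-bromo-4,6-dimethoxybenzaldehyde
Product: 8 2-bromo-4,6-dimethoxyphenol, via aryl formate 7 (not isolated)
Conditions: mCPBA (1.1 equiv), CH2Cl2, 0 °C → rt; NaHCO3 wash; then K2CO3 (cat.), MeOH, rt
Reagents that add atoms: mCPBA O=C(OO)c1cccc(Cl)c1
Why: Baeyer–Villiger (Dakin-type) oxidation; ortho- and para-methoxy groups make aryl migration fast.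

Step 4 (key step)
Reactants: 8 2-bromo-4,6-dimethoxyphenol; 5 2-(3,5-dimethoxyphenoxy)-3,5-dimethoxyphenol
Product: 10 1-bromo-6-(3,5-dimethoxyphenoxy)-3,7,9-trimethoxydibenzo[b,d]furan-2-ol, via quinone monoketal 9 (not isolated)
Conditions: 8, PhI(OAc)2 (1.05 equiv), MeOH, 0 °C, 30 min; evaporate; then 5 (1.1 equiv), TFA (0.2 equiv), (CF3)2CHOH/CH2Cl2, 0 → 40 °C
Reagents that add atoms: none
Why: Proposed new method: PhI(OAc)2/MeOH dearomatises the p-methoxyphenol to the quinone monoketal (known), then acid lets the OH of 5 exchange into the ketal carbon and its only free ortho carbon add in a 5-exo Friedel–Crafts/Michael sense to the adjacent bromine-activated enone carbon (the methoxy-bearing enone carbon is deactivated), and loss of two MeOH rearomatises the ring, so the furan oxygen and the C–C bond are placed without ambiguity; the closest known reaction type is the acid/HFIP-promoted coupling of quinone monoacetals with phenols (Kita) and [3+2] benzofuran annulations of quinone monoketals with 1,3-dinucleophiles.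

Step 5
Reactants: 11 vanillin
Product: 12 2,3-dibromo-4-hydroxy-5-methoxybenzaldehyde (5,6-dibromovanillin)
Conditions: Br2 (2.3 equiv), Fe powder (cat.), AcOH, rt → 60 °C
Reagents that add atoms: bromine BrBr
Why: Electrophilic aromatic bromination; the first bromine enters ortho to OH and the second, Fe-catalysed, para to OMe, a known two-fold bromination of vanillin.

Step 6
Reactants: 12 2,3-dibromo-4-hydroxy-5-methoxybenzaldehyde
Product: 15 2,3-dibromo-5-methoxy-1,4-benzoquinone, via aryl formate 13 (not isolated), via hydroquinone 14 (not isolated)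
Conditions: 30 % H2O2, H2SO4 (cat.), MeOH, rt; extractive work-up; then FeCl3, MeOH/H2O, rt
Reagents that add atoms: hydrogen peroxide OO
Why: Acid-catalysed Dakin oxidation of the p-hydroxybenzaldehyde to the hydroquinone, then FeCl3 oxidation; this oxidative dearomatisation turns the arene into a bis-electrophilic quinone.

Step 7
Reactants: 15 2,3-dibromo-5-methoxy-1,4-benzoquinone; 2 3,5-dimethoxyphenol
Product: 16 3-bromo-2-(3,5-dimethoxyphenoxy)-5-methoxy-1,4-benzoquinone
Conditions: Cs2CO3 (1.0 equiv), MeCN, −20 → 0 °C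
Reagents that add atoms: none
Why: Nucleophilic vinylic substitution (addition–elimination) on a haloquinone; the phenoxide attacks C2, para to OMe, because it is β to the C4 carbonyl that is not deactivated by vinylogous-ester conjugation, and O-attack is favoured for the caesium phenoxide in MeCN at low temperature.

Step 8
Reactants: 16 3-bromo-2-(3,5-dimethoxyphenoxy)-5-methoxy-1,4-benzoquinone; 10 1-bromo-6-(3,5-dimethoxyphenoxy)-3,7,9-trimethoxydibenzo[b,d]furan-2-ol
Product: 17 2-(3,5-dimethoxyphenoxy)-3-{[1-bromo-6-(3,5-dimethoxyphenoxy)-3,7,9-trimethoxydibenzo[b,d]furan-2-yl]oxy}-5-methoxy-1,4-benzoquinone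
Conditions: Cs2CO3 (1.1 equiv), DMF, 0 °C → rt
Reagents that add atoms: none
Why: Second addition–elimination at the remaining C–Br (bromide is the better leaving group); the phenoxide of 10 has both ortho positions blocked, so only O-attack is possible.

Step 9
Reactants: 17 the bis(aryloxy)quinone
Product: 19 phlorofucofuroeckol A octamethyl ether (every OH methylated except the one ortho to the 3,5-dimethoxyphenoxy group on the dioxin ring), via hydroquinone 18 (not isolated)
Conditions: Na2S2O4, THF/H2O, rt (extract under Ar); then CuI (20 mol %), N,N-dimethylglycine (40 mol %), Cs2CO3, degassed dioxane, 100 °C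
Reagents that add atoms: none
Why: Dithionite reduction of the quinone, then intramolecular Ullmann O-arylation; only the hydroquinone OH ortho to the diaryl ether can reach the ring bromide, so the six-membered dibenzo-p-dioxin closes with fixed regiochemistry.

Step 10
Reactants: 19 phlorofucofuroeckol A octamethyl ether
Product: 20 phlorofucofuroeckol A
Conditions: BBr3 (20 equiv), CH2Cl2, −78 °C → rt; then MeOH/H2O
Reagents that add atoms: none
Why: Lewis-acid (BBr3) cleavage of all eight aryl methyl ethers; diaryl ether, furan and dioxin C–O bonds are inert under these conditions and the product has no stereocentre.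

**Compound list**
1 | 2-bromo-3,5-dimethoxybenzaldehyde | O=Cc1cc(OC)cc(OC)c1Br | starting material
2 | 3,5-dimethoxyphenol | COc1cc(O)cc(OC)c1 | starting material
3 | 2-(3,5-dimethoxyphenoxy)-3,5-dimethoxybenzaldehyde | O=Cc1cc(OC)cc(OC)c1Oc1cc(OC)cc(OC)c1 | intermediate
4 | 2-(3,5-dimethoxyphenoxy)-3,5-dimethoxyphenyl formate | O=COc1cc(OC)cc(OC)c1Oc1cc(OC)cc(OC)c1 | intermediate
5 | 2-(3,5-dimethoxyphenoxy)-3,5-dimethoxyphenol | Oc1cc(OC)cc(OC)c1Oc1cc(OC)cc(OC)c1 | intermediate
6 | 2-bromo-4,6-dimethoxybenzaldehyde | O=Cc1c(Br)cc(OC)cc1OC | starting material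
7 | 2-bromo-4,6-dimethoxyphenyl formate | O=COc1c(Br)cc(OC)cc1OC | intermediate
8 | 2-bromo-4,6-dimethoxyphenol | Oc1c(Br)cc(OC)cc1OC | intermediate
9 | 2-bromo-4,4,6-trimethoxycyclohexa-2,5-dien-1-one | COC1=CC(OC)(OC)C=C(Br)C1=O | intermediate
10 | 1-bromo-6-(3,5-dimethoxyphenoxy)-3,7,9-trimethoxydibenzo[b,d]furan-2-ol | Oc1c(OC)cc2oc3c(Oc4cc(OC)cc(OC)c4)c(OC)cc(OC)c3c2c1Br | intermediate
11 | vanillin (4-hydroxy-3-methoxybenzaldehyde) | O=Cc1ccc(O)c(OC)c1 | starting material
12 | 2,3-dibromo-4-hydroxy-5-methoxybenzaldehyde | O=Cc1cc(OC)c(O)c(Br)c1Br | intermediate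
13 | 2,3-dibromo-4-hydroxy-5-methoxyphenyl formate | O=COc1cc(OC)c(O)c(Br)c1Br | intermediate
14 | 2,3-dibromo-5-methoxybenzene-1,4-diol | Oc1cc(OC)c(O)c(Br)c1Br | intermediate
15 | 2,3-dibromo-5-methoxy-1,4-benzoquinone | O=C1C=C(OC)C(=O)C(Br)=C1Br | intermediate
16 | 3-bromo-2-(3,5-dimethoxyphenoxy)-5-methoxy-1,4-benzoquinone | O=C1C=C(OC)C(=O)C(Br)=C1Oc1cc(OC)cc(OC)c1 | intermediate
17 | 2-(3,5-dimethoxyphenoxy)-3-{[1-bromo-6-(3,5-dimethoxyphenoxy)-3,7,9-trimethoxydibenzo[b,d]furan-2-yl]oxy}-5-methoxy-1,4-benzoquinone | O=C1C=C(OC)C(=O)C(Oc2c(OC)cc3oc4c(Oc5cc(OC)cc(OC)c5)c(OC)cc(OC)c4c3c2Br)=C1Oc1cc(OC)cc(OC)c1 | intermediate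
18 | 2-(3,5-dimethoxyphenoxy)-3-{[1-bromo-6-(3,5-dimethoxyphenoxy)-3,7,9-trimethoxydibenzo[b,d]furan-2-yl]oxy}-5-methoxybenzene-1,4-diol | Oc1cc(OC)c(O)c(Oc2c(OC)cc3oc4c(Oc5cc(OC)cc(OC)c5)c(OC)cc(OC)c4c3c2Br)c1Oc1cc(OC)cc(OC)c1 | intermediate
19 | phlorofucofuroeckol A octamethyl ether (free OH ortho to the aryloxy group on the dioxin ring) | COc1cc(OC)cc(Oc2c(O)cc(OC)c3c2Oc2c(OC)cc4oc5c(Oc6cc(OC)cc(OC)c6)c(OC)cc(OC)c5c4c2O3)c1 | intermediate
20 | phlorofucofuroeckol A | Oc1cc(O)cc(Oc2c(O)cc(O)c3c2Oc2c(O)cc4oc5c(Oc6cc(O)cc(O)c6)c(O)cc(O)c5c4c2O3)c1 | target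

**Totals**
Total steps: 10. Longest linear sequence: 6 steps (1 → 2 → 4 → 8 → 9 → 10; the vanillin branch 5 → 6 → 7 → 8 → 9 → 10 is equally long).

**Three steps most likely to fail**

Step 4 (ketal annulation; the ionised ketal may react at the wrong carbons, or 5 may attack through its para carbon). The fallback sets out from 8 and 5 and returns at 10. It works at the quinone oxidation level: oxidative demethylation of 8 with CAN in aqueous MeCN gives 2-bromo-6-methoxy-1,4-benzoquinone F1. Acid-promoted Friedel–Crafts conjugate addition of 5 (TFA, HFIP) at the CH next to C–Br gives the biaryl hydroquinone 3-bromo-2-[3-(3,5-dimethoxyphenoxy)-2-hydroxy-4,6-dimethoxyphenyl]-5-methoxybenzene-1,4-diol F2. Cyclodehydration (TsOH, toluene, Dean–Stark) then closes the furan to 10. This classical quinone–phenol condensation is weaker in one respect: the closure can also expel MeOH from the neighbouring methoxy group, so an isomeric furan may need to be separated.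

Step 7 (the ambident, carbon-nucleophilic 3,5-dimethoxyphenoxide may C-alkylate the quinone or attack the wrong carbon). The fallback sets out from 12 and 2 and returns at 16. The diaryl ether is made before dearomatisation: Cu-catalysed Ullmann coupling of 2 at the formyl-activated C–Br of 12 (CuI, N,N-dimethylglycine, Cs2CO3, dioxane) gives 3-bromo-2-(3,5-dimethoxyphenoxy)-4-hydroxy-5-methoxybenzaldehyde F3. Dakin oxidation (H2O2, cat. H2SO4, MeOH) passes through 3-bromo-2-(3,5-dimethoxyphenoxy)-4-hydroxy-5-methoxyphenyl formate F4 to 3-bromo-2-(3,5-dimethoxyphenoxy)-5-methoxybenzene-1,4-diol F5, which FeCl3 oxidises to 16.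

Step 9 (Cu-mediated closure at a hindered bay bromide with an air-sensitive hydroquinone). The fallback sets out from 18, generated from 17 with dithionite as before, and returns at 19. The ring is closed photochemically instead of by metal catalysis: irradiation (about 300 nm, degassed MeCN) of the 2-(2-bromoaryloxy)phenol unit effects the intramolecular photosubstitution known for "predioxin" phenoxyphenols. No new compound is involved.

**Further compounds**
F1 | step 4 | 2-bromo-6-methoxy-1,4-benzoquinone | COC1=CC(=O)C=C(Br)C1=O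
F2 | step 4 | 3-bromo-2-[3-(3,5-dimethoxyphenoxy)-2-hydroxy-4,6-dimethoxyphenyl]-5-methoxybenzene-1,4-diol | Oc1cc(OC)c(O)c(Br)c1-c1c(O)c(Oc2cc(OC)cc(OC)c2)c(OC)cc1OC
F3 | step 7 | 3-bromo-2-(3,5-dimethoxyphenoxy)-4-hydroxy-5-methoxybenzaldehyde | O=Cc1cc(OC)c(O)c(Br)c1Oc1cc(OC)cc(OC)c1
F4 | step 7 | 3-bromo-2-(3,5-dimethoxyphenoxy)-4-hydroxy-5-methoxyphenyl formate | O=COc1cc(OC)c(O)c(Br)c1Oc1cc(OC)cc(OC)c1
F5 | step 7 | 3-bromo-2-(3,5-dimethoxyphenoxy)-5-methoxybenzene-1,4-diol | Oc1cc(OC)c(O)c(Br)c1Oc1cc(OC)cc(OC)c1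
F0 | step 9 | none | none
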